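**Retrosynthetic overview**
- The hydroxyquinone is traced back to the symmetric resorcinol dimethyl ether 1,3-dimethoxy-2-methyl-5-nonadecylbenzene. The key step forms one new aryl C–O bond by C–H oxygenation and removes both O-methyl groups oxidatively and hydrolytically in one flask.
- The two free ring positions of that ether are equivalent, so the oxygenation has no regiochemical choice.
- The ring methyl is disconnected at the carbon between the two methoxy groups (directed ortho-lithiation, MeI).
- The C19 chain is disconnected at its benzylic C–C bond: 3,5-dimethoxybenzyl bromide plus octadecylmagnesium chloride (C1 + C18).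
- No ring is formed: the only ring is the benzene ring bought in the benzyl bromide, and it is dearomatised to the quinone in the last step.

Assumption: the target has no stereocentre and no stereogenic double bond, so it is achiral and no stereocontrol is needed.

**Route**

Step 1
Reactants: 1 1-(bromomethyl)-3,5-dimethoxybenzene (3,5-dimethoxybenzyl bromide); 2 octadecylmagnesium chloride (commercial solution in THF)
Product: 3 1,3-dimethoxy-5-nonadecylbenzene
Conditions: Li2CuCl4 (3 mol%), THF, −10 °C to rt, slow addition of 2
Reagents that add atoms: none
Why: Kochi-type copper-catalysed Grignard cross-coupling (Kumada-type sp3–sp3), in which the alkylcuprate formed from 2 and Li2CuCl4 displaces the reactive benzylic bromide faster than halogen–magnesium exchange, the aryl methyl ethers are inert, and no stereocentre is formed.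

Step 2
Reactants: 3 1,3-dimethoxy-5-nonadecylbenzene
Product: 5 1,3-dimethoxy-2-methyl-5-nonadecylbenzene, via aryllithium 4 (not isolated)
Conditions: n-BuLi, TMEDA, THF, 0 °C to rt; then MeI, 0 °C to rt
Reagents that add atoms: iodomethane (MeI), CI
Why: Directed ortho-metalation, in which the two methoxy groups cooperatively direct n-BuLi to the ring C–H between them (the most acidic site) and the resulting aryllithium is methylated by SN2 on MeI, with no stereocentre formed.

Step 3
Reactants: 5 1,3-dimethoxy-2-methyl-5-nonadecylbenzene
Product: 8 Capiquinone C (3-hydroxy-2-methyl-5-nonadecyl-1,4-benzoquinone), via phenol 6 (not isolated), via methoxyquinone 7 (not isolated)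
Conditions: PhI(OCOCF3)2 (2.1 equiv), H2O (10 equiv), (CF3)2CHOH/CH2Cl2, 0 °C to rt; then 6 M aq. H2SO4, 1,4-dioxane, 40 °C
Reagents that add atoms: water, O
Why: Proposed new method: a one-flask demethylative C–H oxygenation in which PhI(OCOCF3)2 in wet (CF3)2CHOH oxidises the electron-rich arene 5 to its radical cation, water adds at the only kind of free ring position to forge the new aryl C–O bond of phenol 6, a second equivalent oxidises this alkoxyphenol through an aryloxy-λ3-iodane to quinone 7 with loss of methanol (ipso attack of water or ortho-quinone formation would converge on the same product after hydrolysis), and the added acid then cleaves the remaining vinylogous methyl ester by addition–elimination of water, the closest known reaction types being the PhI(OCOCF3)2-induced nucleophilic substitution of phenol ethers via arene radical cations, the trivalent-iodine oxidative dearomatisation of p-alkoxyphenols to p-quinones and the acid hydrolysis of methoxyquinones, with no stereocentre formed.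

**Compound list**
1 | 1-(bromomethyl)-3,5-dimethoxybenzene (3,5-dimethoxybenzyl bromide) | COc1cc(CBr)cc(OC)c1 | starting material
2 | octadecylmagnesium chloride | CCCCCCCCCCCCCCCCCC[Mg]Cl | starting material
3 | 1,3-dimethoxy-5-nonadecylbenzene | CCCCCCCCCCCCCCCCCCCc1cc(OC)cc(OC)c1 | intermediate
4 | (2,6-dimethoxy-4-nonadecylphenyl)lithium (not isolated) | CCCCCCCCCCCCCCCCCCCc1cc(OC)c([Li])c(OC)c1 | intermediate
5 | 1,3-dimethoxy-2-methyl-5-nonadecylbenzene | CCCCCCCCCCCCCCCCCCCc1cc(OC)c(C)c(OC)c1 | intermediate
6 | 2,4-dimethoxy-3-methyl-6-nonadecylphenol (not isolated) | CCCCCCCCCCCCCCCCCCCc1cc(OC)c(C)c(OC)c1O | intermediate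
7 | 3-methoxy-2-methyl-5-nonadecylcyclohexa-2,5-diene-1,4-dione (not isolated) | CCCCCCCCCCCCCCCCCCCC1=CC(=O)C(C)=C(OC)C1=O | intermediate
8 | Capiquinone C, 3-hydroxy-2-methyl-5-nonadecylcyclohexa-2,5-diene-1,4-dione (achiral) | CCCCCCCCCCCCCCCCCCCC1=CC(=O)C(C)=C(O)C1=O | target

**Step count and risks**

Total step count: 3. Longest linear sequence: 3 steps (1 to 3 to 5 to 8).

Steps most likely to fail, most risky first:

Step 3 (the proposed new step). The radical cation of 5 could be diverted to an aryl(phenyl)iodonium salt, to benzylic oxidation or to biaryl coupling, and 8 could be over-oxidised if oxidant is still present during the hydrolysis. The fallback uses known chemistry, sets out from 5 and comes back to the route at 8. Both methyl ethers are cleaved with BBr3 (CH2Cl2, −78 °C to rt) to give 2-methyl-5-nonadecylbenzene-1,3-diol F1. This symmetric resorcinol is then oxidised para to one hydroxyl by the Teuber reaction with (KSO3)2NO (potassium nitrosodisulfonate, Fremy's salt; KH2PO4 buffer, acetone/H2O, rt), which gives 8 directly.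

Step 2. Lithiation of the waxy, poorly soluble 3 may stall, and unreacted 3 differs from 5 by a single CH2, so it is hard to remove. The fallback sets out from 2 and comes back at 5, bypassing 3 and 4. Compound 2 is added to commercial 3,5-dimethoxy-4-methylbenzaldehyde (THF, 0 °C), which already carries the ring methyl, to give racemic 1-(3,5-dimethoxy-4-methylphenyl)nonadecan-1-ol F2. Its benzylic C–O bond is then removed by hydrogenolysis (H2, Pd/C, AcOH, cat. H2SO4, 50 °C) to give 5; the stereocentre of the alcohol is erased in this step.

Step 1. Halogen–magnesium exchange can give the bibenzyl homodimer and reduced 3,5-dimethoxytoluene in place of the cross-coupled product. The fallback replaces the cross-coupling by olefination and hydrogenation, sets out from 1 and comes back at 3. Compound 1 is heated with PPh3 (toluene, reflux) to give (3,5-dimethoxybenzyl)triphenylphosphonium bromide F3. Its ylide (KOtBu, THF, 0 °C) undergoes Wittig reaction with octadecanal to give 1,3-dimethoxy-5-(nonadec-1-en-1-yl)benzene F4 as a Z/E mixture. Hydrogenation (H2, Pd/C, EtOAc, rt) converts both isomers to 3.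

Further compounds
F1 | step 3 | 2-methyl-5-nonadecylbenzene-1,3-diol | CCCCCCCCCCCCCCCCCCCc1cc(O)c(C)c(O)c1
F2 | step 2 | 1-(3,5-dimethoxy-4-methylphenyl)nonadecan-1-ol (racemic) | CCCCCCCCCCCCCCCCCCC(O)c1cc(OC)c(C)c(OC)c1
F3 | step 1 | (3,5-dimethoxybenzyl)triphenylphosphonium bromide | COc1cc(C[P+](c2ccccc2)(c2ccccc2)c2ccccc2)cc(OC)c1.[Br-]
F4 | step 1 | 1,3-dimethoxy-5-(nonadec-1-en-1-yl)benzene (Z/E mixture, geometry left open) | CCCCCCCCCCCCCCCCCC=Cc1cc(OC)cc(OC)c1
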